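The cyclohexane ring (C10–C15) is opened retrosynthetically at C11–C12 and C13–C14, so that C12–C13 comes from an acrylate. The precursor is the ten-membered oxecane already formed as an exocyclic enol ether (C11=CH2) with a CMe2–CHO arm on C10. Hydrogen-atom transfer from an iron hydride turns the enol ether into the tertiary α-alkoxy radical at C11; it adds to the acrylate and the resulting enolate closes on the C14 aldehyde. The step exploits the fully substituted C11 (methyl, ring oxygen O–C3, two ring carbons): its methyl and both new ring bonds arise in one operation, C10 controlling C11. The C14 carbonyl later becomes the equatorial bromide.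

Key step: step 13

Remark: atoms are numbered C1–C15 along the diterpene chain (C1=C2 vinyl, C3 ether carbon with methyl and vinyl, C6/C7 epoxide, C10/C11 ring fusion, C12/C13 ring CH2, C14 CHBr, C15 CMe2); the target is (3R,6S,7S,10S,11S,14S). Commercial (R)-(−)-linalool is assumed enantiopure and both antipodes of the two organocatalysts available.

Step 1
Reactants: 1 (R)-(−)-linalool
Product: 2 (2E,6R)-2,6-dimethylocta-2,7-diene-1,6-diol
Conditions: SeO2 (cat.), t-BuOOH, salicylic acid (cat.), CH2Cl2, rt
Reagents that add atoms: tert-butyl hydroperoxide, CC(C)(C)OO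
Why: Allylic oxidation (selenium dioxide ene reaction then [2,3]-sigmatropic shift) should functionalise only the (E)-methyl group of the trisubstituted alkene; C3 comes unchanged from the chiral pool.

Step 2
Reactants: 2 (2E,6R)-2,6-dimethylocta-2,7-diene-1,6-diol
Product: 3 (3R,6E)-8-bromo-3,7-dimethylocta-1,6-dien-3-ol
Conditions: CBr4, PPh3, CH2Cl2, 0 °C
Reagents that add atoms: carbon tetrabromide, BrC(Br)(Br)Br
Why: Appel reaction: the primary allylic alcohol is substituted with retention of the (E)-alkene while the tertiary alcohol should be inert at 0 °C.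

Step 3
Reactants: 3 (3R,6E)-8-bromo-3,7-dimethylocta-1,6-dien-3-ol; 4 acetaldehyde N,N-dimethylhydrazone
Product: 6 (4E,8R)-8-hydroxy-4,8-dimethyldeca-4,9-dienal, via dimethylhydrazone 5 (not isolated)
Conditions: 4 and LiN(iPr)2 (2.2 equiv each), THF, −78 to 0 °C; then 3; then aq. oxalic acid, Et2O, 0 °C
Reagents that add atoms: water, O
Why: Alkylation of the lithiated hydrazone (aza-enolate, SN2 at the primary allylic bromide) adds C9–C10, and mild hydrolysis unmasks the aldehyde.

Step 4
Reactants: 6 (4E,8R)-8-hydroxy-4,8-dimethyldeca-4,9-dienal; 7 nitromethane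
Product: 9 (3R,6E,10E)-3,7-dimethyl-11-nitroundeca-1,6,10-trien-3-ol, via nitro alcohol 8 (not isolated)
Conditions: KOtBu (10 mol%), MeNO2/THF, 0 °C; then MsCl, Et3N, CH2Cl2, 0 °C
Reagents that add atoms: none
Why: Henry reaction followed by base-induced elimination of the mesylate should give the conjugated (E)-nitroalkene (C10=C11).

Step 5
Reactants: 9 (3R,6E,10E)-3,7-dimethyl-11-nitroundeca-1,6,10-trien-3-ol; 10 2-methylpropanal
Product: 11 (3S,6E,10R)-10-hydroxy-2,2,6,10-tetramethyl-3-(nitromethyl)dodeca-6,11-dienal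
Conditions: chiral primary amine–thiourea from trans-cyclohexane-1,2-diamine (10 mol%, the antipode that gives 3S), H2O (5 equiv), CH2Cl2, rt
Reagents that add atoms: none
Why: Enamine-catalysed Michael addition of an α,α-disubstituted aldehyde to a nitroalkene forms C10–C15; the bifunctional catalyst (enamine plus hydrogen-bonded nitro group) fixes the face of attack and so sets C10 (S).

Step 6
Reactants: 11 (3S,6E,10R)-10-hydroxy-2,2,6,10-tetramethyl-3-(nitromethyl)dodeca-6,11-dienal
Product: 12 (3S,6E,10R)-10-hydroxy-2,2,6,10-tetramethyl-3-(nitromethyl)dodeca-6,11-dienoic acid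
Conditions: NaClO2, NaH2PO4, 2-methylbut-2-ene, t-BuOH/H2O, 0 °C to rt
Reagents that add atoms: sodium chlorite, [Na+].[O-]Cl=O
Why: Pinnick oxidation converts only the aldehyde (C14); the scavenger alkene protects the two C=C bonds from hypochlorite.

Step 7
Reactants: 12 (3S,6E,10R)-10-hydroxy-2,2,6,10-tetramethyl-3-(nitromethyl)dodeca-6,11-dienoic acid
Product: 13 (3S)-3-[(3E,7R)-7-hydroxy-3,7-dimethylnona-3,8-dien-1-yl]-2,2-dimethylbutanedioic acid
Conditions: NaNO2, AcOH, DMSO, 35 °C
Reagents that add atoms: water, O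
Why: Nitrous acid should turn the primary nitro group (C11) via nitrolic acid and nitrile oxide into the carboxylic acid (Nef-type oxidation) without enolising C10.

Step 8
Reactants: 13 (3S)-3-[(3E,7R)-7-hydroxy-3,7-dimethylnona-3,8-dien-1-yl]-2,2-dimethylbutanedioic acid
Product: 15 2-[(3S,6E,10R)-10-ethenyl-6,10-dimethyl-2-oxo-1-oxacyclodec-6-en-3-yl]-2-methylpropanoic acid, via cyclic anhydride 14 (not isolated)
Conditions: DCC, CH2Cl2, rt, filter; then KN(SiMe3)2 (1.0 equiv), THF (0.5 mM), −78 to 0 °C; dil. HCl to pH 4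
Reagents that add atoms: none
Why: The 1,4-diacid closes to the five-membered anhydride and the tertiary alkoxide should then acylate itself at the less hindered C11 carbonyl (alkoxide opening of a cyclic anhydride used as macrolactonisation), high dilution and the geminal substituents favouring the ten-membered ring.

Step 9
Reactants: 15 2-[(3S,6E,10R)-10-ethenyl-6,10-dimethyl-2-oxo-1-oxacyclodec-6-en-3-yl]-2-methylpropanoic acid
Product: 16 2-[(3S,6E,10R)-10-ethenyl-6,10-dimethyl-2-oxo-1-oxacyclodec-6-en-3-yl]-N-methoxy-N,2-dimethylpropanamide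
Conditions: MeNHOMe·HCl, EDC·HCl, HOAt (cat.), iPr2NEt, CH2Cl2, rt
Reagents that add atoms: N,O-dimethylhydroxylamine hydrochloride, CNOC.Cl
Why: Carbodiimide coupling turns the free C14 acid into the N-methoxy-N-methylamide, which should survive methylenation and is reduced to the aldehyde in step 12.

Step 10
Reactants: 16 N-methoxy-N-methylamide of the ten-membered lactone
Product: 17 (6S,7S)-6,7-epoxide of 16
Conditions: L-fructose-derived diacetonide ketone (30 mol%), KHSO5, K2CO3, Bu4NHSO4, MeCN/CH2(OMe)2/aq. buffer pH 10.5, 0 °C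
Reagents that add atoms: potassium peroxymonosulfate, [K+].[O-]S(=O)(=O)OO
Why: Shi epoxidation: the chiral dioxirane should attack the electron-rich trisubstituted C6=C7 bond in preference to the vinyl group and set C6 and C7 (6S,7S) under reagent control.

Step 11
Reactants: 17 (6S,7S)-epoxy lactone amide
Product: 18 exocyclic enol ether (lactone C11=O of 17 replaced by C11=CH2)
Conditions: Cp2Ti(μ-Cl)(μ-CH2)AlMe2, pyridine, THF/toluene, −40 to 0 °C; aq. NaOH
Reagents that add atoms: Cp2Ti(μ-Cl)(μ-CH2)AlMe2, C=[Ti](C1C=CC=C1)C1C=CC=C1.C[Al](C)Cl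
Why: Tebbe methylenation should convert the lactone carbonyl (more reactive than the hindered amide) into the enol ether; low temperature avoids Claisen rearrangement of the allyl vinyl ether formed.

Step 12
Reactants: 18 exocyclic enol ether amide
Product: 19 enol ether aldehyde (C14 amide of 18 reduced to CHO)
Conditions: iBu2AlH, THF, −78 °C; aq. sodium potassium tartrate
Reagents that add atoms: none
Why: The N-methoxy-N-methylamide is reduced through its stable aluminium chelate to the aldehyde; enol ether and epoxide should be inert to the hydride at −78 °C.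

Step 13
Reactants: 19 enol ether aldehyde; 20 allyl acrylate
Product: 23 annulated hydroxy ester (target skeleton carrying OH at C14 and CO2-allyl at C13; epimers at C13/C14), via C11 radical 21 (not isolated), via ester-stabilised C13 radical 22 (not isolated)
Conditions: Fe(acac)3 (30 mol%), PhSiH3 (2.5 equiv), 20 (3 equiv), THF/i-PrOH 4:1, 25 °C
Reagents that add atoms: none
Why: An iron hydride formed from Fe(acac)3 and PhSiH3 transfers a hydrogen atom to the terminal carbon of the electron-rich 1,1-disubstituted enol ether, giving the tertiary α-alkoxy radical at C11 (21), which adds to C12 of allyl acrylate; radical 22 is reduced to an iron enolate whose C13 attacks the C14 aldehyde (radical–polar crossover). The closest known reaction type is the hydrogen-atom-transfer-initiated radical conjugate addition/aldol annulation of alkenes with unsaturated carbonyl compounds, here with an enol ether as the donor alkene. The only ring closed is the cyclohexane, by a 6-(enolexo)-exo-trig aldol between C13 and C14 after the intermolecular C11–C12 bond; the oxecane is already in place. C11 should be set by addition of the acrylate to the radical face anti to the CMe2 group on C10, with the ring oxygen gauche to C9 and the new methyl next to H-10 (allylic strain), which places O-11 trans to C9 on the new ring. C13 and C14 form as mixtures and are erased in steps 14 to 17. The step needs chemoselectivity for the enol ether over the monosubstituted vinyl group and aldol closure faster than protonation of the enolate; the first rests on the much faster hydrogen-atom transfer to the enol ether, the second on the six-membered closure onto an unenolisable aldehyde, and the epoxide should be inert.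

Step 14
Reactants: 23 annulated hydroxy ester
Product: 24 β-keto ester (C14 ketone with CO2-allyl at C13; epimers at C13)
Conditions: 1,1,1-triacetoxy-1,1-dihydro-1,2-benziodoxol-3(1H)-one, NaHCO3, CH2Cl2, rt
Reagents that add atoms: none
Why: Dess–Martin oxidation of the secondary alcohol gives the β-keto ester and removes the C14 stereocentre.

Step 15
Reactants: 24 β-keto ester
Product: 26 C14 ketone (target with C=O in place of CHBr), via keto acid 25 (not isolated)
Conditions: Pd(PPh3)4 (5 mol%), morpholine, THF, rt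
Reagents that add atoms: none
Why: Palladium-catalysed deallylation (π-allyl transfer to morpholine) frees the β-keto acid, which loses CO2 and leaves C13 as CH2; the allylic ether at C3 is not a leaving group.

Step 16
Reactants: 26 C14 ketone
Product: 28 14,14-dibromide, via hydrazone 27 (not isolated)
Conditions: N2H4·H2O, EtOH, 50 °C; then CuBr2, Et3N, MeOH, 0 °C
Reagents that add atoms: copper dibromide, Br[Cu]Br
Why: Hydrazone halogenation: CuBr2 oxidises the hydrazone through a diazo/copper carbenoid that takes up two bromides to give the geminal dibromide.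

Step 17
Reactants: 28 14,14-dibromide
Product: 29 target CNP0243863.1, (3R,6S,7S,10S,11S,14S)
Conditions: Bu3SnH (1.05 equiv), Et3B (cat.), air, toluene, −20 °C
Reagents that add atoms: none
Why: Radical monodebromination: the α-bromo radical at C14 should take hydrogen from Bu3SnH on the face anti to the axial methyl of C15 (axial delivery), so that bromine stays equatorial and C14 is set (S).

Compound list
1 | (R)-(−)-linalool, (3R)-3,7-dimethylocta-1,6-dien-3-ol | C=C[C@@](O)(C)CCC=C(C)C | starting material
2 | (2E,6R)-2,6-dimethylocta-2,7-diene-1,6-diol | C=C[C@@](O)(C)CC/C=C(\C)CO | intermediate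
3 | (3R,6E)-8-bromo-3,7-dimethylocta-1,6-dien-3-ol | C=C[C@@](O)(C)CC/C=C(\C)CBr | intermediate
4 | acetaldehyde N,N-dimethylhydrazone | CC=NN(C)C | starting material
5 | (3R,6E)-10-(dimethylhydrazinylidene)-3,7-dimethyldeca-1,6-dien-3-ol (not isolated) | C=C[C@@](O)(C)CC/C=C(\C)CCC=NN(C)C | intermediate
6 | (4E,8R)-8-hydroxy-4,8-dimethyldeca-4,9-dienal | C=C[C@@](O)(C)CC/C=C(\C)CCC=O | intermediate
7 | nitromethane | C[N+](=O)[O-] | starting material
8 | (3R,6E)-3,7-dimethyl-11-nitroundeca-1,6-diene-3,10-diol, C10 epimers (not isolated) | C=C[C@@](O)(C)CC/C=C(\C)CCC(O)C[N+](=O)[O-] | intermediate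
9 | (3R,6E,10E)-3,7-dimethyl-11-nitroundeca-1,6,10-trien-3-ol | C=C[C@@](O)(C)CC/C=C(\C)CC/C=C/[N+](=O)[O-] | intermediate
10 | 2-methylpropanal | CC(C)C=O | starting material
11 | (3S,6E,10R)-10-hydroxy-2,2,6,10-tetramethyl-3-(nitromethyl)dodeca-6,11-dienal | C=C[C@@](O)(C)CC/C=C(\C)CC[C@H](C[N+](=O)[O-])C(C)(C)C=O | intermediate
12 | (3S,6E,10R)-10-hydroxy-2,2,6,10-tetramethyl-3-(nitromethyl)dodeca-6,11-dienoic acid | C=C[C@@](O)(C)CC/C=C(\C)CC[C@H](C[N+](=O)[O-])C(C)(C)C(=O)O | intermediate
13 | (3S)-3-[(3E,7R)-7-hydroxy-3,7-dimethylnona-3,8-dien-1-yl]-2,2-dimethylbutanedioic acid | C=C[C@@](O)(C)CC/C=C(\C)CC[C@H](C(=O)O)C(C)(C)C(=O)O | intermediate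
14 | (4S)-4-[(3E,7R)-7-hydroxy-3,7-dimethylnona-3,8-dien-1-yl]-3,3-dimethyloxolane-2,5-dione (not isolated) | C=C[C@@](O)(C)CC/C=C(\C)CC[C@H]1C(C)(C)C(=O)OC1=O | intermediate
15 | 2-[(3S,6E,10R)-10-ethenyl-6,10-dimethyl-2-oxo-1-oxacyclodec-6-en-3-yl]-2-methylpropanoic acid (ten-membered lactone, O-C3 to C11) | C=C[C@@]1(C)CC/C=C(\C)CC[C@H](C(=O)O1)C(C)(C)C(=O)O | intermediate
16 | 2-[(3S,6E,10R)-10-ethenyl-6,10-dimethyl-2-oxo-1-oxacyclodec-6-en-3-yl]-N-methoxy-N,2-dimethylpropanamide | C=C[C@@]1(C)CC/C=C(\C)CC[C@H](C(=O)O1)C(C)(C)C(=O)N(C)OC | intermediate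
17 | (6S,7S)-6,7-epoxide of 16, (3R,6S,7S,10S) | C=C[C@@]1(C)CC[C@@H]2O[C@@]2(C)CC[C@H](C(=O)O1)C(C)(C)C(=O)N(C)OC | intermediate
18 | exocyclic enol ether: C11=CH2 in place of the lactone C=O of 17 | C=C[C@@]1(C)CC[C@@H]2O[C@@]2(C)CC[C@H](C(=C)O1)C(C)(C)C(=O)N(C)OC | intermediate
19 | enol ether aldehyde: C14 amide of 18 reduced to CHO | C=C[C@@]1(C)CC[C@@H]2O[C@@]2(C)CC[C@H](C(=C)O1)C(C)(C)C=O | intermediate
20 | allyl acrylate, prop-2-en-1-yl prop-2-enoate | C=CC(=O)OCC=C | starting material
21 | tertiary α-alkoxy radical at C11 from 19 (not isolated) | C=C[C@@]1(C)CC[C@@H]2O[C@@]2(C)CC[C@H]([C](C)O1)C(C)(C)C=O | intermediate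
22 | adduct of 21 to 20, radical at C13 next to the ester, (11S) (not isolated) | C=C[C@@]1(C)CC[C@@H]2O[C@@]2(C)CC[C@H]([C@@](C)(O1)C[CH]C(=O)OCC=C)C(C)(C)C=O | intermediate
23 | annulated hydroxy ester: target skeleton with OH at C14 and CO2-allyl at C13, (3R,6S,7S,10S,11S), epimers at C13/C14 | C=C[C@@]1(C)CC[C@@H]2O[C@@]2(C)CC[C@H]2C(C)(C)C(O)C(C(=O)OCC=C)C[C@]2(C)O1 | intermediate
24 | β-keto ester: C14 ketone with CO2-allyl at C13, epimers at C13 | C=C[C@@]1(C)CC[C@@H]2O[C@@]2(C)CC[C@H]2C(C)(C)C(=O)C(C(=O)OCC=C)C[C@]2(C)O1 | intermediate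
25 | β-keto acid from 24 (not isolated) | C=C[C@@]1(C)CC[C@@H]2O[C@@]2(C)CC[C@H]2C(C)(C)C(=O)C(C(=O)O)C[C@]2(C)O1 | intermediate
26 | C14 ketone, (3R,6S,7S,10S,11S) | C=C[C@@]1(C)CC[C@@H]2O[C@@]2(C)CC[C@H]2C(C)(C)C(=O)CC[C@]2(C)O1 | intermediate
27 | C14 hydrazone of 26 (not isolated) | C=C[C@@]1(C)CC[C@@H]2O[C@@]2(C)CC[C@H]2C(C)(C)C(=NN)CC[C@]2(C)O1 | intermediate
28 | 14,14-dibromide | C=C[C@@]1(C)CC[C@@H]2O[C@@]2(C)CC[C@H]2C(C)(C)C(Br)(Br)CC[C@]2(C)O1 | intermediate
29 | CNP0243863.1, (3R,6S,7S,10S,11S,14S) | C=C[C@@]1(C)CC[C@@H]2O[C@@]2(C)CC[C@H]2C(C)(C)[C@@H](Br)CC[C@]2(C)O1 | target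

Total step count: 17. Longest linear sequence: 17 steps (the route is linear from 1).

Steps most likely to fail

Step 13. The enolate formed after the radical addition may be protonated before it reaches the aldehyde, hydrogen-atom transfer may also reach the vinyl group, and facial selectivity at C11 may be poor. The fallback sets out from 18 and comes back at 24; it separates radical addition from ring closure. The same iron hydride conditions with 20 give the open-chain adduct F1, which still carries the amide. LiN(SiMe3)2 in THF at −78 °C then closes the ring by intramolecular acylation of the ester enolate (C13) with the N-methoxy-N-methylamide (C14) to give 24.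

Step 8. Intermolecular acylation may outrun closure of the ten-membered ring, and enolisation of the activated C11 carbonyl may erode the configuration at C10. The fallback sets out from 3 and 10 and comes back at 16; the hindered ester is made between two molecules and the ring is closed by C–C bond formation. NaSO2Ph in DMF converts 3 into the allylic sulfone F2. In parallel, Henry reaction and dehydration of (tert-butyldimethylsilyloxy)acetaldehyde with 7 give the nitroalkene F3. Addition of 10 under the conditions of step 5 gives the nitro aldehyde F4, buffered KMnO4 oxidises both termini to the diacid F5, and DCC gives the anhydride F6. DMAP-promoted acylation of the tertiary alcohol of F2 with F6, run concentrated and at the less hindered carbonyl, gives the half ester F7, which is converted as in step 9 into the amide F8. Buffered fluoride frees the alcohol F9 and I2/PPh3/imidazole gives the iodide F10. KN(SiMe3)2 at high dilution alkylates the sulfone-stabilised C8 carbanion with C9–I to give the macrocyclic sulfone F11, and SmI2 removes the sulfonyl group to give 16.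

Step 16. The hindered hydrazone may eliminate to the vinyl bromide instead of taking up a second bromide, and the copper bromide may open the epoxide. The fallback sets out from 26 and comes back at 29; it replaces the radical route by substitution with inversion. LiBH(sBu)3 in THF at −78 °C attacks the ketone from the equatorial side to give the axial alcohol F12. Tf2O and pyridine give the triflate F13, and Bu4NBr in toluene displaces it with inversion to place bromine equatorial in 29.

Further compounds
F1 | step 13 | radical adduct of 18 to allyl acrylate (C11 quaternary ether carrying CH2CH2CO2-allyl, amide retained) | C=C[C@@]1(C)CC[C@@H]2O[C@@]2(C)CC[C@H]([C@@](C)(O1)CCC(=O)OCC=C)C(C)(C)C(=O)N(C)OC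
F2 | step 8 | (3R,6E)-3,7-dimethyl-8-(phenylsulfonyl)octa-1,6-dien-3-ol | C=C[C@@](O)(C)CC/C=C(\C)CS(=O)(=O)c1ccccc1
F3 | step 8 | (E)-tert-butyldimethyl[(3-nitroprop-2-en-1-yl)oxy]silane | CC(C)(C)[Si](C)(C)OC/C=C/[N+](=O)[O-]
F4 | step 8 | (3S)-3-{[(tert-butyldimethylsilyl)oxy]methyl}-2,2-dimethyl-4-nitrobutanal | CC(C)(C)[Si](C)(C)OC[C@H](C[N+](=O)[O-])C(C)(C)C=O
F5 | step 8 | (3R)-3-{[(tert-butyldimethylsilyl)oxy]methyl}-2,2-dimethylbutanedioic acid | CC(C)(C)[Si](C)(C)OC[C@H](C(=O)O)C(C)(C)C(=O)O
F6 | step 8 | (4R)-4-{[(tert-butyldimethylsilyl)oxy]methyl}-3,3-dimethyloxolane-2,5-dione | CC(C)(C)[Si](C)(C)OC[C@H]1C(C)(C)C(=O)OC1=O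
F7 | step 8 | half ester of F6 with the tertiary alcohol of F2 (C11 ester, free C14 acid) | C=C[C@@](C)(CC/C=C(\C)CS(=O)(=O)c1ccccc1)OC(=O)[C@@H](CO[Si](C)(C)C(C)(C)C)C(C)(C)C(=O)O
F8 | step 8 | N-methoxy-N-methylamide of F7 | C=C[C@@](C)(CC/C=C(\C)CS(=O)(=O)c1ccccc1)OC(=O)[C@@H](CO[Si](C)(C)C(C)(C)C)C(C)(C)C(=O)N(C)OC
F9 | step 8 | primary alcohol (C9-OH) from F8 | C=C[C@@](C)(CC/C=C(\C)CS(=O)(=O)c1ccccc1)OC(=O)[C@@H](CO)C(C)(C)C(=O)N(C)OC
F10 | step 8 | primary iodide (C9-I) from F9 | C=C[C@@](C)(CC/C=C(\C)CS(=O)(=O)c1ccccc1)OC(=O)[C@@H](CI)C(C)(C)C(=O)N(C)OC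
F11 | step 8 | ten-membered lactone amide carrying PhSO2 at C8 (epimers at C8) | C=C[C@@]1(C)CC/C=C(\C)C(S(=O)(=O)c2ccccc2)C[C@H](C(=O)O1)C(C)(C)C(=O)N(C)OC
F12 | step 16 | (14R)-alcohol, axial hydroxyl at C14 | C=C[C@@]1(C)CC[C@@H]2O[C@@]2(C)CC[C@H]2C(C)(C)[C@H](O)CC[C@]2(C)O1
F13 | step 16 | (14R)-trifluoromethanesulfonate of F12 | C=C[C@@]1(C)CC[C@@H]2O[C@@]2(C)CC[C@H]2C(C)(C)[C@H](OS(=O)(=O)C(F)(F)F)CC[C@]2(C)O1
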